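**Retrosynthetic overview**

1. Target 26 comes from lactone 23 by three end-group operations (desilylation, acetylation, PMB removal). The only ring, the 5,6-dihydro-2H-pyran-2-one, is formed once, in step 16.
2. Key disconnection: the C4–C5 ring bond (vinylic CH to ring CH2) of 23 is cut to the open-chain bromo ester 20. Forward, a triazolylidene-catalysed β-umpolung annulation makes the acrylate β-carbon nucleophilic, lets it displace the primary bromide and then restores the C3=C4 double bond, so ring, ring bond and conjugated endocyclic alkene arise in one metal-free operation.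
3. Enabling feature: in the ring O1–C2(=O)–C3(=C4H)–C5H2–C6H, the atoms C2/C3/C4 are an α-branched acrylate whose β-carbon C4 carries only hydrogen, its ester oxygen O1 sits on C6, and C5 next to C6 is a primary CH2. A leaving group on C5 is therefore held six atoms from an umpoled C4, and the hydrogen regained at C3 lets the catalyst leave.
4. Ester 20 comes from bromohydrin 14 and acid 19 (Steglich). The four-carbon core of 14 (CH2Br–CH(OH)–C(=)–CH2O) is L-erythrulose, which supplies the C6 stereocentre; a Wittig reaction (ketone 10 + ylide 11) joins it to a C7 piece cut out of nerol, which supplies the Z allylic alcohol end.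
5. Acid 19 comes from triethyl phosphonoacetate, 5-bromo-2-methylpent-2-ene and formaldehyde (alkylation, Horner–Wadsworth–Emmons methylenation, saponification).

Key step: step 16

Remark: the ring atoms of the dihydropyranone are called O1, C2 (C=O), C3, C4, C5, C6 throughout; commercial L-erythrulose (sold as a syrup) is assumed to be dried to the monomeric ketose before use. PMB = 4-methoxybenzyl, TBDPS = tert-butyldiphenylsilyl.

**Route**

Step 1
Reactants: 1 nerol, (2Z)-3,7-dimethylocta-2,6-dien-1-ol
Product: 2 neryl PMB ether, 1-({[(2Z)-3,7-dimethylocta-2,6-dien-1-yl]oxy}methyl)-4-methoxybenzene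
Conditions: NaH, 4-methoxybenzyl chloride, Bu4NI (cat.), THF/DMF, 0 °C to rt
Reagents that add atoms: 4-methoxybenzyl chloride, COc1ccc(CCl)cc1
Why: Williamson ether synthesis on the primary allylic alkoxide; no stereocentre is made and the Z-alkene is not touched.

Step 2
Reactants: 2 neryl PMB ether
Product: 3 3-[(3Z)-5-[(4-methoxybenzyl)oxy]-3-methylpent-3-en-1-yl]-2,2-dimethyloxirane (racemic at the oxirane CH)
Conditions: mCPBA (1.0 equiv), CH2Cl2, −20 °C to 0 °C
Reagents that add atoms: meta-chloroperoxybenzoic acid, OOC(=O)c1cccc(Cl)c1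
Why: Prilezhaev epoxidation is electrophilic and should go first to the trialkyl 6,7-alkene, the 2,3-alkene being deactivated by its allylic C–O bond; the epoxide stereocentre is of no consequence because it is cleaved in step 3.

Step 3
Reactants: 3 terminal epoxide
Product: 4 (4Z)-6-[(4-methoxybenzyl)oxy]-4-methylhex-4-enal
Conditions: H5IO6, THF/H2O, 0 °C
Reagents that add atoms: none
Why: Acid-mediated hydration of the epoxide followed in the same pot by periodate glycol cleavage (Malaprade reaction) excises the terminal three-carbon unit as acetone and leaves the aldehyde with the Z-alkene intact.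

Step 4
Reactants: 4 aldehyde
Product: 5 (4Z)-6-[(4-methoxybenzyl)oxy]-4-methylhex-4-en-1-ol
Conditions: NaBH4, MeOH, 0 °C
Reagents that add atoms: none
Why: Chemoselective borohydride reduction of the aldehyde to the primary alcohol.

Step 5
Reactants: 5 primary alcohol
Product: 6 (2Z)-6-iodo-1-[(4-methoxybenzyl)oxy]-3-methylhex-2-ene
Conditions: I2, PPh3, imidazole, CH2Cl2, 0 °C to rt
Reagents that add atoms: iodine, II
Why: Appel-type iodination, in which iodide displaces the alkoxyphosphonium ion at the primary carbon by SN2.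

Step 6
Reactants: 6 primary iodide
Product: 7 [(4Z)-6-[(4-methoxybenzyl)oxy]-4-methylhex-4-en-1-yl]triphenylphosphonium iodide
Conditions: PPh3, MeCN, reflux
Reagents that add atoms: triphenylphosphine, c1ccc(cc1)P(c1ccccc1)c1ccccc1
Why: SN2 quaternisation of triphenylphosphine by the primary iodide gives the Wittig salt.

Step 7
Reactants: 8 L-erythrulose, (3S)-1,3,4-trihydroxybutan-2-one
Product: 9 1-[(4S)-2,2-dimethyl-1,3-dioxolan-4-yl]-2-hydroxyethan-1-one
Conditions: 2,2-dimethoxypropane, acetone, camphorsulfonic acid (cat.), rt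
Reagents that add atoms: 2,2-dimethoxypropane, COC(C)(C)OC
Why: Acid-catalysed transacetalisation closes the five-membered dioxolane on the vicinal 3,4-diol and leaves the 1-hydroxyl free; the stereocentre comes from the chiral pool and its C–O bond is not broken.

Step 8
Reactants: 9 erythrulose acetonide
Product: 10 2-[(tert-butyldiphenylsilyl)oxy]-1-[(4S)-2,2-dimethyl-1,3-dioxolan-4-yl]ethan-1-one
Conditions: TBDPSCl, imidazole, DMF, 0 °C to rt
Reagents that add atoms: tert-butyl(chloro)diphenylsilane, CC(C)(C)[Si](Cl)(c1ccccc1)c1ccccc1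
Why: Silylation of the remaining primary hydroxyl gives an acid-stable ether that survives the acetal hydrolysis of step 10.

Step 9
Reactants: 7 phosphonium iodide; 10 silyloxy ketone
Product: 12 tert-butyl{[(2E,6Z)-2-[(4R)-2,2-dimethyl-1,3-dioxolan-4-yl]-8-[(4-methoxybenzyl)oxy]-6-methylocta-2,6-dien-1-yl]oxy}diphenylsilane, via phosphonium ylide 11 (not isolated)
Conditions: KN(SiMe3)2, THF, −78 °C; then 10, −78 °C to rt
Reagents that add atoms: none
Why: Wittig olefination of an α-alkoxy ketone with a non-stabilised ylide under salt-free conditions, in which the ylide chain is expected to be placed cis to the small CH2O group and trans to the branched dioxolane (the known cis-directing effect of an α-alkoxymethyl group, reinforced here by sterics), which is the E geometry of the target; the α-stereocentre, held in the dioxolane ring, should survive the cold, fast addition.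

Step 10
Reactants: 12 alkene acetonide
Product: 13 (2R,3E,7Z)-3-{[(tert-butyldiphenylsilyl)oxy]methyl}-9-[(4-methoxybenzyl)oxy]-7-methylnona-3,7-diene-1,2-diol
Conditions: AcOH/H2O (4:1), 40 °C
Reagents that add atoms: none
Why: Acid hydrolysis of the isopropylidene acetal, under which the silyl ether, the PMB ether and the allylic stereocentre are stable.

Step 11
Reactants: 13 diol
Product: 14 (2R,3E,7Z)-1-bromo-3-{[(tert-butyldiphenylsilyl)oxy]methyl}-9-[(4-methoxybenzyl)oxy]-7-methylnona-3,7-dien-2-ol
Conditions: CBr4 (1.05 equiv), PPh3 (1.05 equiv), CH2Cl2, 0 °C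
Reagents that add atoms: carbon tetrabromide, BrC(Br)(Br)Br
Why: Appel reaction with one equivalent of reagent, which for a terminal 1,2-diol should deliver bromide to the unhindered primary carbon (opening of the cyclic dioxaphosphorane at CH2) and leave the secondary allylic hydroxyl and its configuration untouched.

Step 12
Reactants: 15 triethyl phosphonoacetate; 16 5-bromo-2-methylpent-2-ene
Product: 17 ethyl 2-(diethoxyphosphoryl)-6-methylhept-5-enoate (racemic)
Conditions: NaH, DMSO, rt to 60 °C
Reagents that add atoms: none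
Why: SN2 C-alkylation of the sodium phosphonoacetate anion by the primary homoallylic bromide.

Step 13
Reactants: 17 alkylated phosphonate
Product: 18 ethyl 6-methyl-2-methylidenehept-5-enoate
Conditions: aqueous formaldehyde, K2CO3, THF/H2O, rt
Reagents that add atoms: formaldehyde, C=O
Why: Horner–Wadsworth–Emmons olefination with formaldehyde gives the α-branched (1,1-disubstituted) acrylate.

Step 14
Reactants: 18 ethyl ester
Product: 19 6-methyl-2-methylidenehept-5-enoic acid
Conditions: LiOH, THF/H2O, rt; then aqueous HCl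
Reagents that add atoms: lithium hydroxide, [Li+].[OH-]
Why: Saponification of the ethyl ester by acyl–oxygen cleavage; the α-branched acrylate is a poor acceptor for hydroxide, so conjugate addition should not compete.

Step 15
Reactants: 14 bromohydrin; 19 acrylic acid
Product: 20 (2R,3E,7Z)-1-bromo-3-{[(tert-butyldiphenylsilyl)oxy]methyl}-9-[(4-methoxybenzyl)oxy]-7-methylnona-3,7-dien-2-yl 6-methyl-2-methylidenehept-5-enoate
Conditions: DCC, DMAP (cat.), CH2Cl2, 0 °C to rt
Reagents that add atoms: none
Why: Steglich esterification acylates the secondary allylic hydroxyl without breaking its C–O bond (retention at the stereocentre) under nearly neutral conditions that avoid epoxide closure of the bromohydrin.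

Step 16
Reactants: 20 bromo ester
Product: 23 (6S)-6-[(2E,6Z)-1-[(tert-butyldiphenylsilyl)oxy]-8-[(4-methoxybenzyl)oxy]-6-methylocta-2,6-dien-2-yl]-3-(4-methylpent-3-en-1-yl)-5,6-dihydro-2H-pyran-2-one, via deoxy-Breslow enediamine 21 (not isolated), via C4-triazolium lactone bromide 22 (not isolated)
Conditions: 1,3,4-triphenyl-1,2,4-triazolium tetrafluoroborate (15 mol %), K3PO4 (2.5 equiv), 1,2-dimethoxyethane (0.02 M), 80 °C
Reagents that add atoms: none
Why: Proposed new method: the triazolylidene adds to the unsubstituted β-carbon (C4) of the α-branched acrylate and a 1,2-proton shift gives the deoxy-Breslow enediamine 21, in which C4 is nucleophilic (umpolung); C4 then displaces the primary bromide at C5 in a 6-exo-tet SN2 closure of the O1–C2–C3–C4–C5–C6 ring to give triazolium salt 22, and phosphate removes the acidic C3–H so that the carbene leaves by E1cB and the C3=C4 bond is restored inside the ring. The closest known reaction types are the carbene-catalysed intramolecular β-alkylation of enoates that carry a halide or tosylate on a carbon tether and the carbene-catalysed tail-to-tail dimerisation of methacrylates, both of which run through the same kind of deoxy-Breslow intermediate; new here is that the electrophile hangs on the ester oxygen, so that a lactone and not a carbocycle is closed. No stereocentre is formed: C6 comes from L-erythrulose and neither its C–H nor its C–O bond takes part, so its configuration should be carried through unchanged (the change of descriptor from R in 20 to S in 23 is a priority change only). The selectivity needed is C4- versus C3- or O-alkylation and ring closure versus dimerisation: attack of the enolate carbon C3 on C5 would be a 5-(enolendo)-exo-tet closure, which is stereoelectronically disfavoured, the soft bromide leaving group (chosen over a sulfonate) disfavours O-alkylation to a ketene acetal, and high dilution suppresses the intermolecular pathway. The position of the new double bond is fixed because only C3–H is acidic in 22, and the substrate carries only silyl and benzyl ethers beside the reacting ester, so the carbene has no second ester or free hydroxyl for acyl transfer.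

Step 17
Reactants: 23 silyl-protected lactone
Product: 24 (6S)-6-[(2E,6Z)-1-hydroxy-8-[(4-methoxybenzyl)oxy]-6-methylocta-2,6-dien-2-yl]-3-(4-methylpent-3-en-1-yl)-5,6-dihydro-2H-pyran-2-one
Conditions: HF·pyridine, pyridine, THF, 0 °C to rt
Reagents that add atoms: none
Why: Fluoride-driven cleavage of the Si–O bond of the primary silyl ether (desilylation); lactone, enoate and PMB ether are inert to buffered HF.

Step 18
Reactants: 24 allylic alcohol
Product: 25 (2E,6Z)-8-[(4-methoxybenzyl)oxy]-6-methyl-2-[(2S)-5-(4-methylpent-3-en-1-yl)-6-oxo-3,6-dihydro-2H-pyran-2-yl]octa-2,6-dien-1-yl acetate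
Conditions: Ac2O, pyridine, DMAP (cat.), CH2Cl2, 0 °C
Reagents that add atoms: acetic anhydride, CC(=O)OC(C)=O
Why: DMAP-catalysed acetylation of the primary allylic alcohol, the only free hydroxyl in the molecule.

Step 19
Reactants: 25 PMB-protected acetate
Product: 26 target, (2E,6Z)-8-hydroxy-6-methyl-2-[(2S)-5-(4-methylpent-3-en-1-yl)-6-oxo-3,6-dihydro-2H-pyran-2-yl]octa-2,6-dien-1-yl acetate
Conditions: DDQ, CH2Cl2/pH 7 phosphate buffer, 0 °C
Reagents that add atoms: none
Why: Oxidative cleavage of the PMB ether by DDQ (hydride abstraction to the benzylic oxocarbenium ion, then hydrolysis), which should leave acetate, lactone and the isolated trisubstituted alkenes untouched and reveal the Z allylic alcohol.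

**Compound list**

1 | nerol, (2Z)-3,7-dimethylocta-2,6-dien-1-ol | CC(C)=CCC/C(C)=C\CO | starting material
2 | 1-({[(2Z)-3,7-dimethylocta-2,6-dien-1-yl]oxy}methyl)-4-methoxybenzene | CC(C)=CCC/C(C)=C\COCc1ccc(OC)cc1 | intermediate
3 | 3-[(3Z)-5-[(4-methoxybenzyl)oxy]-3-methylpent-3-en-1-yl]-2,2-dimethyloxirane (racemic) | CC1(C)OC1CC/C(C)=C\COCc1ccc(OC)cc1 | intermediate
4 | (4Z)-6-[(4-methoxybenzyl)oxy]-4-methylhex-4-enal | O=CCC/C(C)=C\COCc1ccc(OC)cc1 | intermediate
5 | (4Z)-6-[(4-methoxybenzyl)oxy]-4-methylhex-4-en-1-ol | OCCC/C(C)=C\COCc1ccc(OC)cc1 | intermediate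
6 | (2Z)-6-iodo-1-[(4-methoxybenzyl)oxy]-3-methylhex-2-ene | ICCC/C(C)=C\COCc1ccc(OC)cc1 | intermediate
7 | [(4Z)-6-[(4-methoxybenzyl)oxy]-4-methylhex-4-en-1-yl]triphenylphosphonium iodide | [I-].c1ccc(cc1)[P+](c1ccccc1)(c1ccccc1)CCC/C(C)=C\COCc1ccc(OC)cc1 | intermediate
8 | L-erythrulose, (3S)-1,3,4-trihydroxybutan-2-one | OCC(=O)[C@@H](O)CO | starting material
9 | 1-[(4S)-2,2-dimethyl-1,3-dioxolan-4-yl]-2-hydroxyethan-1-one | OCC(=O)[C@@H]1COC(C)(C)O1 | intermediate
10 | 2-[(tert-butyldiphenylsilyl)oxy]-1-[(4S)-2,2-dimethyl-1,3-dioxolan-4-yl]ethan-1-one | CC(C)(C)[Si](OCC(=O)[C@@H]1COC(C)(C)O1)(c1ccccc1)c1ccccc1 | intermediate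
11 | {(4Z)-6-[(4-methoxybenzyl)oxy]-4-methylhex-4-en-1-ylidene}triphenylphosphorane (ylide, formed in situ) | c1ccc(cc1)P(=CCC/C(C)=C\COCc1ccc(OC)cc1)(c1ccccc1)c1ccccc1 | intermediate
12 | tert-butyl{[(2E,6Z)-2-[(4R)-2,2-dimethyl-1,3-dioxolan-4-yl]-8-[(4-methoxybenzyl)oxy]-6-methylocta-2,6-dien-1-yl]oxy}diphenylsilane | CC(C)(C)[Si](OC/C(=C\CC/C(C)=C\COCc1ccc(OC)cc1)[C@@H]1COC(C)(C)O1)(c1ccccc1)c1ccccc1 | intermediate
13 | (2R,3E,7Z)-3-{[(tert-butyldiphenylsilyl)oxy]methyl}-9-[(4-methoxybenzyl)oxy]-7-methylnona-3,7-diene-1,2-diol | CC(C)(C)[Si](OC/C(=C\CC/C(C)=C\COCc1ccc(OC)cc1)[C@@H](O)CO)(c1ccccc1)c1ccccc1 | intermediate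
14 | (2R,3E,7Z)-1-bromo-3-{[(tert-butyldiphenylsilyl)oxy]methyl}-9-[(4-methoxybenzyl)oxy]-7-methylnona-3,7-dien-2-ol | CC(C)(C)[Si](OC/C(=C\CC/C(C)=C\COCc1ccc(OC)cc1)[C@@H](O)CBr)(c1ccccc1)c1ccccc1 | intermediate
15 | triethyl phosphonoacetate, ethyl 2-(diethoxyphosphoryl)acetate | CCOC(=O)CP(=O)(OCC)OCC | starting material
16 | 5-bromo-2-methylpent-2-ene | CC(C)=CCCBr | starting material
17 | ethyl 2-(diethoxyphosphoryl)-6-methylhept-5-enoate (racemic) | CCOC(=O)C(CCC=C(C)C)P(=O)(OCC)OCC | intermediate
18 | ethyl 6-methyl-2-methylidenehept-5-enoate | CCOC(=O)C(=C)CCC=C(C)C | intermediate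
19 | 6-methyl-2-methylidenehept-5-enoic acid | OC(=O)C(=C)CCC=C(C)C | intermediate
20 | (2R,3E,7Z)-1-bromo-3-{[(tert-butyldiphenylsilyl)oxy]methyl}-9-[(4-methoxybenzyl)oxy]-7-methylnona-3,7-dien-2-yl 6-methyl-2-methylidenehept-5-enoate | CC(C)(C)[Si](OC/C(=C\CC/C(C)=C\COCc1ccc(OC)cc1)[C@@H](OC(=O)C(=C)CCC=C(C)C)CBr)(c1ccccc1)c1ccccc1 | intermediate
21 | (2R,3E,7Z)-1-bromo-3-{[(tert-butyldiphenylsilyl)oxy]methyl}-9-[(4-methoxybenzyl)oxy]-7-methylnona-3,7-dien-2-yl 6-methyl-2-[(1,3,4-triphenyl-1,4-dihydro-5H-1,2,4-triazol-5-ylidene)methyl]hept-5-enoate (deoxy-Breslow enediamine; acyl C2 and enediamine geometry unspecified; formed in situ) | CC(C)(C)[Si](OC/C(=C\CC/C(C)=C\COCc1ccc(OC)cc1)[C@@H](OC(=O)C(CCC=C(C)C)C=C1N(c2ccccc2)N=C(c2ccccc2)N1c1ccccc1)CBr)(c1ccccc1)c1ccccc1 | intermediate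
22 | 5-{(6S)-6-[(2E,6Z)-1-[(tert-butyldiphenylsilyl)oxy]-8-[(4-methoxybenzyl)oxy]-6-methylocta-2,6-dien-2-yl]-3-(4-methylpent-3-en-1-yl)-2-oxooxan-4-yl}-1,3,4-triphenyl-4H-1,2,4-triazol-1-ium bromide (C3 and C4 of the oxanone unspecified; formed in situ) | CC(C)(C)[Si](OC/C(=C\CC/C(C)=C\COCc1ccc(OC)cc1)[C@@H]1CC(C2=[N+](c3ccccc3)N=C(c3ccccc3)N2c2ccccc2)C(CCC=C(C)C)C(=O)O1)(c1ccccc1)c1ccccc1.[Br-] | intermediate
23 | (6S)-6-[(2E,6Z)-1-[(tert-butyldiphenylsilyl)oxy]-8-[(4-methoxybenzyl)oxy]-6-methylocta-2,6-dien-2-yl]-3-(4-methylpent-3-en-1-yl)-5,6-dihydro-2H-pyran-2-one | CC(C)(C)[Si](OC/C(=C\CC/C(C)=C\COCc1ccc(OC)cc1)[C@@H]1CC=C(CCC=C(C)C)C(=O)O1)(c1ccccc1)c1ccccc1 | intermediate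
24 | (6S)-6-[(2E,6Z)-1-hydroxy-8-[(4-methoxybenzyl)oxy]-6-methylocta-2,6-dien-2-yl]-3-(4-methylpent-3-en-1-yl)-5,6-dihydro-2H-pyran-2-one | OC/C(=C\CC/C(C)=C\COCc1ccc(OC)cc1)[C@@H]1CC=C(CCC=C(C)C)C(=O)O1 | intermediate
25 | (2E,6Z)-8-[(4-methoxybenzyl)oxy]-6-methyl-2-[(2S)-5-(4-methylpent-3-en-1-yl)-6-oxo-3,6-dihydro-2H-pyran-2-yl]octa-2,6-dien-1-yl acetate | CC(=O)OC/C(=C\CC/C(C)=C\COCc1ccc(OC)cc1)[C@@H]1CC=C(CCC=C(C)C)C(=O)O1 | intermediate
26 | (2E,6Z)-8-hydroxy-6-methyl-2-[(2S)-5-(4-methylpent-3-en-1-yl)-6-oxo-3,6-dihydro-2H-pyran-2-yl]octa-2,6-dien-1-yl acetate | CC(=O)OC/C(=C\CC/C(C)=C\CO)[C@@H]1CC=C(CCC=C(C)C)C(=O)O1 | target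

**Step count and risks**

Total steps: 19. Longest linear sequence: 14 steps (1–6, 9–11, 15–19).

Risk 1, step 16 (proposed new method). Three processes may defeat the ring closure. The azolium enolate formed on carbene addition may be O-alkylated by the neighbouring C5–Br (five-membered ketene acetal) before the proton shift. The preferred Z conformation of the ester may keep C4 and C5 apart, so that intermolecular tail-to-tail dimerisation takes over. The carbene itself may be alkylated, which stops turnover. The fallback uses known chemistry and closes the ring at C3=C4 instead. It sets out from diol 13: NaIO4 in THF/H2O cleaves the glycol to enal F1, giving up the erythrulose-derived stereocentre. Asymmetric allylboration with (−)-B-allyldiisopinocampheylborane (Et2O, −78 °C, si-face attack) should then give (S)-homoallylic alcohol F2. Steglich esterification of F2 with acid 19 gives trienyl ester F3. Ring-closing metathesis with the second-generation Hoveyda–Grubbs catalyst (toluene, 80 °C) between the allyl terminus and the 1,1-disubstituted acrylate alkene, the only unhindered olefins, comes back to the route at lactone 23.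

Risk 2, step 9. Oxaphosphetane formation may show too little geometric control (E/Z mixture at the new trisubstituted alkene), and the basic ylide may enolise and so epimerise the α-alkoxy ketone. The fallback is a stepwise Horner–Wittig olefination with separation at the adduct stage. It sets out from iodide 6 and ketone 10: Michaelis–Arbuzov reaction of 6 with ethyl diphenylphosphinite (neat, 120 °C) gives phosphine oxide F4. Lithiation (n-BuLi, THF, −78 °C) and addition to 10 gives β-hydroxy phosphine oxide F5, whose diastereomers are separated on silica. Stereospecific syn-elimination (NaH, DMF, 50 °C) of the diastereomer that leads to the E-alkene comes back to the route at 12.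

Risk 3, step 11. Site selectivity may be lost: the secondary allylic hydroxyl may also be activated, leading to an allylic bromide by allylic transposition or to a dibromide, or the bromohydrin may close to the epoxide. The fallback is a two-stage sulfonate route from diol 13: Bu2SnO-catalysed tosylation (TsCl, Et3N, CH2Cl2, 0 °C), selective for the primary hydroxyl of a 1,2-diol through the stannylene acetal, gives hydroxy tosylate F6. Bromide displacement (LiBr, acetone, 50 °C) comes back to the route at bromohydrin 14.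

**Further compounds**

F1 | step 16 | (2E,6Z)-2-{[(tert-butyldiphenylsilyl)oxy]methyl}-8-[(4-methoxybenzyl)oxy]-6-methylocta-2,6-dienal | CC(C)(C)[Si](OC/C(=C\CC/C(C)=C\COCc1ccc(OC)cc1)C=O)(c1ccccc1)c1ccccc1
F2 | step 16 | (4S,5E,9Z)-5-{[(tert-butyldiphenylsilyl)oxy]methyl}-11-[(4-methoxybenzyl)oxy]-9-methylundeca-1,5,9-trien-4-ol | CC(C)(C)[Si](OC/C(=C\CC/C(C)=C\COCc1ccc(OC)cc1)[C@@H](O)CC=C)(c1ccccc1)c1ccccc1
F3 | step 16 | (4S,5E,9Z)-5-{[(tert-butyldiphenylsilyl)oxy]methyl}-11-[(4-methoxybenzyl)oxy]-9-methylundeca-1,5,9-trien-4-yl 6-methyl-2-methylidenehept-5-enoate | CC(C)(C)[Si](OC/C(=C\CC/C(C)=C\COCc1ccc(OC)cc1)[C@@H](OC(=O)C(=C)CCC=C(C)C)CC=C)(c1ccccc1)c1ccccc1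
F4 | step 9 | {(4Z)-6-[(4-methoxybenzyl)oxy]-4-methylhex-4-en-1-yl}diphenylphosphine oxide | O=P(CCC/C(C)=C\COCc1ccc(OC)cc1)(c1ccccc1)c1ccccc1
F5 | step 9 | (6Z)-1-[(tert-butyldiphenylsilyl)oxy]-2-[(4S)-2,2-dimethyl-1,3-dioxolan-4-yl]-3-(diphenylphosphoryl)-8-[(4-methoxybenzyl)oxy]-6-methyloct-6-en-2-ol (C2 and C3 unspecified, diastereomers separated) | CC(C)(C)[Si](OCC(O)(C(CC/C(C)=C\COCc1ccc(OC)cc1)P(=O)(c1ccccc1)c1ccccc1)[C@@H]1COC(C)(C)O1)(c1ccccc1)c1ccccc1
F6 | step 11 | (2R,3E,7Z)-3-{[(tert-butyldiphenylsilyl)oxy]methyl}-2-hydroxy-9-[(4-methoxybenzyl)oxy]-7-methylnona-3,7-dien-1-yl 4-methylbenzenesulfonate | CC(C)(C)[Si](OC/C(=C\CC/C(C)=C\COCc1ccc(OC)cc1)[C@@H](O)COS(=O)(=O)c1ccc(C)cc1)(c1ccccc1)c1ccccc1
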